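At the last reading the north-west run stands at 67.8% of its starting material, and the north-east run at 77.6% of its coupling partner, the limiting reagent.

| setting | north-west | north-east | west |
|---|---|---|---|
| starting material | 0.150 M | 0.450 M | 0.150 M |
| coupling partner | 0.225 M | 0.225 M | 0.680 M |
| catalyst | 0.00150 M | 0.00150 M | 0.00450 M |
| time |  |  | 180 min |

| run | time / min | [target] / M |
|---|---|---|
| north-west run | 30 | 0.0543 |
| north-west run | 60 | 0.0783 |
| north-west run | 90 | 0.0910 |
| north-west run | 120 | 0.0980 |
| north-west run | 150 | 0.0999 |
| north-west run | 180 | 0.1017 |
| north-east run | 30 | 0.1126 |
| north-east run | 60 | 0.1477 |
| north-east run | 90 | 0.1610 |
| north-east run | 120 | 0.1714 |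
| north-east run | 150 | 0.1731 |
| north-east run | 180 | 0.1746 |

(readings scatter by 0.002 M)

1. the power of [starting material] that the first rate follows, about the charge of the north-west run; measure it at two percent of starting material made into target (one fixed amount of target, the same in the runs compared)
2. target in the west run at 180 min, as a share of the starting material charged

- Overall: starting material + coupling partner -> target, with catalyst as catalyst.
- Constant volume, constant temperature.
- The analysis sees a species whether free or bound.
- "The second partner" is coupling partner.
- An order is taken over about fifteen percent of the charge, up and down.

Which numbers must you know well for the west run? Start with speed. Over the first interval the apparent second-order constant reads 0.0745 M⁻¹ min⁻¹ north-west and 0.0565 M⁻¹ min⁻¹ north-east, lower in the run that has made more target. I take target to hold catalyst, leaving a free share 1/(1+KP), with P the concentration of target, which gives 0.106 M⁻¹ min⁻¹ unhindered and K = 15.5 M⁻¹. That reckoning takes the starting material to enter in proportion, so my order in it is one. Assuming the rate follows catalyst, which the north-west and north-east runs do not test at their equal charge, I reckon target in the west run to be born on average at 12.9 min.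

Next comes the stall. The forecast says “The stall looks abrupt, more like equilibrium than slow catalyst decay.” It gives 0.8 and 90%. I part from it here: at the last readings, target over the product of starting material and coupling partner reckoned as remaining reads 17.1 M⁻¹ north-west and 12.6 M⁻¹ north-east, apart by more than the 0.499 M⁻¹ that one reading's scatter gives north-east. So I balance making against loss late in the north-east run, where the free share is 27.1%, counting the partner that lost target has consumed. That gives the late loss constant, the fraction of standing target gone per minute 9.97 × 10⁻⁴ min⁻¹. My west yield is 84.6%. Doubling the birth time moves that by about 1.1 percentage points, less than the 15 points my late loss takes, so the late loss constant is the number to know well.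

The flask gives 1.0 and 82.8%.

    catalyst + starting material + coupling partner → target + catalyst (69.00 M⁻² min⁻¹)
    catalyst + target ⇌ catalyst-product complex, settled at all times (10.10 M⁻¹)
    target → decomposed product (0.001128 min⁻¹)

The binding of catalyst and target into catalyst-product complex moves that west yield little. Put to the north-west run, the late loss constant gives a loss of 2.03% of the starting material charged per 30 min at the last reading, while the readings rose 1.20% over the last interval.

The readings are simulated for an exercise, and the scatter is random.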